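The earlier runs and the new flask were computed from invented constants, noise included.

These flasks are slow: ochre needed 25.0 h to reach 78 % of Q.

all flasks: L 2 mol%
- violet: E 0.0039 M; run made earlier
- blue: E 0.0070 M; run made earlier
- ochre: E 0.015 M; run made earlier
- birch: E 0.014 M; time 25 h
- elm: E 0.0040 M; time 50 h

- violet (time / h: Q / %): 2.00: 11; 6.00: 25; 12.0: 36; 20.0: 46; 25.0: 52
- blue (time / h: Q / %): 2.00: 14; 4.00: 21; 8.00: 32; 12.0: 44; 25.0: 62
- ochre (time / h: Q / %): 5.00: 35; 10.0: 54; 15.0: 63; 20.0: 73; 25.0: 78

(readings scatter by 2 percentage points)

- what is said of Q includes G
- G is a solid; its amount is given per volume of the solution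
- what may be going on: G <-> Q; 2 J -> X; E + J -> Q + J; L -> 2 Z; E + Z -> J + Q
- where the amount of E changes, what is given in equivalents or mol% on it follows

- the winner by amount of Q, in percent of the E charged; "neither" if no more than 2 percentage points parts them (birch / elm / neither)
- how much Q is there at the end, in percent of the E charged: birch
- how much Q is there at the end, in percent of the E charged: elm

*How does E fall?* E goes to Q through J. J is made from Z and lost in pairs, so I take J as settled where making equals loss (quasi-steady state), and J then goes as the root of L. The loss of E is pseudo-first-order, and I call the logarithm of one over the fraction of E left the dose.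

*What does the charge do?* L is a fixed mol% of E, so at a fixed time the dose goes with the root of the charge.

*Do the runs agree?* Reduced to ochre's charge, the doses at 25.0 h are 1.44 for violet, 1.42 for blue and 1.51 for ochre. Their mean is the reference dose, 1.46, a reading with the scatter of its readings.

*Birch?* The root of the charge gives a dose of 1.41, so I reckon 75.5 % of Q.

*Elm runs to 50 h, past every reading. What then?* L decays, so the rate fades. Ochre's doses at 10.0 h and at twice that time stand in the ratio 1.69, so I read a share 0.690 of the rate as left after 10.0 h. If that share holds for each further 10.0 h, the dose at 50 h stands to the dose at 25.0 h as 1.39. With its own charge and time, elm's dose becomes 1.05, so I reckon 64.9 % of Q, less than birch.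

*And crystals?* The steps that use E hold neither G nor dissolved Q as a reactant, and the count of Q includes G.

The forecast, reasoning that “the radical level and first-order rate should scale” with the root of E, gave birch 76 % (73 % to 79 %), elm 64 % (59 % to 70 %) and birch as winner. Those figures differ slightly from mine, but the winner is the same.

Birch gives 75.2 % and elm 63.8 %, so birch wins.

G ⇌ Q, rate k1*(cs1 - [Q]) while solid is left; crystals form when [Q] > cs1 (solubility = 9.80 mM, k = 0.0150 min⁻¹); 2 J → X (k = 2.00 × 10⁸ M⁻¹ s⁻¹); E + J → Q + J, rate k3*[J]*[E] (k = 2.50 × 10⁵ M⁻¹ min⁻¹); L → 2 Z (k = 0.00140 min⁻¹); E + Z → J + Q (k = 74000 M⁻¹ s⁻¹) Birch ended with G at 4.27 %, counted in Q, yet the saturation of Q does not change its figure. Birch's dose from the result is 1.39, against the 1.41 reckoned. A neighbour of birch charged with 0.024 M of E, at the same mol% and time, takes from the reference dose a dose of 1.84, which means 84.1 % of Q. That neighbour stood at 83.8 % of Q, with G at 42.2 % of the charge.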